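The 2,3-dihydrobenzofuran is disconnected across O1–C2 and C3a–C3 into an (E)-stilbene (C2=C3 with both aryl groups in place) and ring A in the disguise of a cyclic 2-diazo-1,3-dione. A chiral dirhodium carbenoid is attacked by C3 and the enolate oxygen captures the C2 benzylic cation, so one operation forges both bonds and both stereocentres; dehydrogenation then aromatises ring A to the C4 phenol. The step exploits two features: C2 is benzylic to the para-oxygenated guaiacyl ring (cation stabilised, regiochemistry fixed) and C3a sits between the oxygen-bearing carbons C4 and C7a, i.e. the 2-position of a 1,3-dione. The styryl arm is added last from the C6 ester.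

Key step: step 5

Remark: atom numbers are those of the benzofuran (O1, C2, C3, C3a, C4–C7, C7a); TIPS = triisopropylsilyl; NTTL = N-(1,8-naphthaloyl)-tert-leucinate.

Assumption: the sense of induction of Rh2(NTTL)4 in step 5 cannot be assigned with confidence in advance; the catalyst enantiomer that leads to the (2S,3S) series is the one used.

Step 1
Reactants: 1 5-bromobenzene-1,3-diol
Product: 2 1-bromo-3,5-bis(triisopropylsilyloxy)benzene
Conditions: TIPSCl (2.4 equiv), imidazole, DMF, rt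
Reagents that add atoms: chlorotriisopropylsilane, CC(C)[Si](Cl)(C(C)C)C(C)C
Why: Imidazole-promoted O-silylation of phenols is routine, and the bulky, base-stable silyl ethers later shield the resorcinol ring from the carbenoid and survive amide bases and hot amine.

Step 2
Reactants: 3 2-methoxy-4-vinylphenol
Product: 4 (2-methoxy-4-vinylphenoxy)triisopropylsilane
Conditions: TIPSCl (1.2 equiv), imidazole, DMF, rt
Reagents that add atoms: chlorotriisopropylsilane, CC(C)[Si](Cl)(C(C)C)C(C)C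
Why: Phenol silylation as in step 1 masks the acidic O–H while keeping the para-oxygen a donor for the later cation at C2.

Step 3
Reactants: 2 1-bromo-3,5-bis(triisopropylsilyloxy)benzene; 4 (2-methoxy-4-vinylphenoxy)triisopropylsilane
Product: 5 (E)-1-[3,5-bis(triisopropylsilyloxy)phenyl]-2-[3-methoxy-4-(triisopropylsilyloxy)phenyl]ethene
Conditions: Pd(OAc)2 (5 mol %), P(o-tol)3 (10 mol %), Et3N, DMF, 100 °C
Reagents that add atoms: none
Why: Mizoroki–Heck arylation of the terminal styrene should proceed by syn-carbopalladation and syn-β-hydride elimination to give the (E)-stilbene.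

Step 4
Reactants: 6 ethyl 3,5-dioxocyclohexane-1-carboxylate
Product: 7 ethyl 4-diazo-3,5-dioxocyclohexane-1-carboxylate
Conditions: 4-AcNHC6H4SO2N3, Et3N, MeCN, 0 °C to rt
Reagents that add atoms: 4-acetamidobenzenesulfonyl azide, CC(=O)Nc1ccc(cc1)S(=O)(=O)N=[N+]=[N-]
Why: Regitz diazo transfer to the doubly activated methylene between the two carbonyl groups is fast and chemoselective under mild amine base.

Step 5
Reactants: 5 (E)-1-[3,5-bis(triisopropylsilyloxy)phenyl]-2-[3-methoxy-4-(triisopropylsilyloxy)phenyl]ethene; 7 ethyl 4-diazo-3,5-dioxocyclohexane-1-carboxylate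
Product: 9 ethyl (2S,3S)-3-[3,5-bis(triisopropylsilyloxy)phenyl]-2-[3-methoxy-4-(triisopropylsilyloxy)phenyl]-4-oxo-2,3,4,5,6,7-hexahydro-1-benzofuran-6-carboxylate (both C6 epimers), via ring-open zwitterion 8 (not isolated)
Conditions: Rh2(NTTL)4 (2 mol %; enantiomer chosen for the 2S,3S product), 7 (1.5 equiv) added over 6 h, PhCF3, 40 °C
Reagents that add atoms: none
Why: The dirhodium tetracarboxylate converts 7 into an electrophilic acceptor/acceptor carbenoid whose carbene carbon (the future C3a) is attacked end-on by the stilbene carbon remote from the para-oxygenated ring (the future C3), giving the C3a–C3 bond and the benzylic cation/enolate dipole 8, which collapses by O-attack on C2 and releases the catalyst. The closest known reaction type is the dirhodium-catalysed formal [3+2] cycloaddition of 2-diazocyclohexane-1,3-diones with vinyl ethers and aryl alkenes, together with the zwitterionic [3+2] annulations of chiral dirhodium carbenoids with trans-anethole-type alkenes. The dihydrofuran ring is closed in a 5-exo-trig (enolendo) O-cyclisation onto the quinone-methide-like cation. C3 becomes stereogenic in the C–C bond-forming event at the rhodium-bound carbon, so the chiral carboxylate wall should select the alkene face (catalyst control, unlike terminal alkenes whose only stereocentre arises after the metal has left), and C2 is set by closure anti to the C3 aryl group (substrate control; trans is also the thermodynamic isomer because C2 can re-ionise). The step needs regioselectivity, secured by the para-silyloxy donor that stabilises cation character only at C2 while the meta-oxygens of the other ring cannot, chemoselectivity for the alkene over the arene rings, secured by the flanking triisopropylsilyl groups, and enantioselectivity from the catalyst.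

Step 6
Reactants: 9 ethyl (2S,3S)-3-[3,5-bis(triisopropylsilyloxy)phenyl]-2-[3-methoxy-4-(triisopropylsilyloxy)phenyl]-4-oxo-2,3,4,5,6,7-hexahydro-1-benzofuran-6-carboxylate
Product: 11 ethyl (2S,3S)-3-[3,5-bis(triisopropylsilyloxy)phenyl]-4-hydroxy-2-[3-methoxy-4-(triisopropylsilyloxy)phenyl]-2,3-dihydro-1-benzofuran-6-carboxylate, via cross-conjugated dienone 10 (not isolated)
Conditions: LiN(i-Pr)2 (1.2 equiv), THF, −78 °C; then PhS(Cl)=N-t-Bu (1.3 equiv), −78 °C to rt
Reagents that add atoms: none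
Why: One-pot ketone dehydrogenation (enolate sulfinimidoylation, then syn-elimination of the sulfenamide) should give dienone 10, whose enolisation is driven by aromatisation of ring A; any regioisomeric enolate leads to the same arene and neither C2–H nor C3–H is acidic, so both stereocentres are untouched.

Step 7
Reactants: 11 ethyl (2S,3S)-3-[3,5-bis(triisopropylsilyloxy)phenyl]-4-hydroxy-2-[3-methoxy-4-(triisopropylsilyloxy)phenyl]-2,3-dihydro-1-benzofuran-6-carboxylate
Product: 12 (2S,3S)-3-[3,5-bis(triisopropylsilyloxy)phenyl]-6-(hydroxymethyl)-2-[3-methoxy-4-(triisopropylsilyloxy)phenyl]-2,3-dihydro-1-benzofuran-4-ol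
Conditions: (i-Bu)2AlH (4 equiv), CH2Cl2, −78 to 0 °C; aq. potassium sodium tartrate
Reagents that add atoms: none
Why: The aluminium hydride reduces the aryl ester to the benzylic alcohol (ester reduction) while the phenol is merely deprotonated and the silyl ethers and the benzylic ether ring are inert.

Step 8
Reactants: 12 (2S,3S)-3-[3,5-bis(triisopropylsilyloxy)phenyl]-6-(hydroxymethyl)-2-[3-methoxy-4-(triisopropylsilyloxy)phenyl]-2,3-dihydro-1-benzofuran-4-ol
Product: 13 (2S,3S)-3-[3,5-bis(triisopropylsilyloxy)phenyl]-4-hydroxy-2-[3-methoxy-4-(triisopropylsilyloxy)phenyl]-2,3-dihydro-1-benzofuran-6-carbaldehyde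
Conditions: activated MnO2 (excess), CH2Cl2, rt
Reagents that add atoms: none
Why: Activated MnO2 oxidises benzylic alcohols selectively to aldehydes without over-oxidation and should leave the hindered meta-phenol alone.

Step 9
Reactants: 13 (2S,3S)-3-[3,5-bis(triisopropylsilyloxy)phenyl]-4-hydroxy-2-[3-methoxy-4-(triisopropylsilyloxy)phenyl]-2,3-dihydro-1-benzofuran-6-carbaldehyde
Product: 14 (2S,3S)-3-[3,5-bis(triisopropylsilyloxy)phenyl]-6-ethenyl-2-[3-methoxy-4-(triisopropylsilyloxy)phenyl]-2,3-dihydro-1-benzofuran-4-ol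
Conditions: Ph3PCH3Br (3 equiv), KOt-Bu (3 equiv), THF, 0 °C to rt
Reagents that add atoms: methyltriphenylphosphonium bromide, C[P+](c1ccccc1)(c1ccccc1)c1ccccc1.[Br-]
Why: Wittig methylenation with the non-stabilised ylide is fast even with the phenoxide present, for which one extra equivalent of ylide is sacrificed.

Step 10
Reactants: 14 (2S,3S)-3-[3,5-bis(triisopropylsilyloxy)phenyl]-6-ethenyl-2-[3-methoxy-4-(triisopropylsilyloxy)phenyl]-2,3-dihydro-1-benzofuran-4-ol; 15 4-iodo-2-methoxyphenol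
Product: 16 (2S,3S)-3-[3,5-bis(triisopropylsilyloxy)phenyl]-6-[(E)-2-(4-hydroxy-3-methoxyphenyl)ethenyl]-2-[3-methoxy-4-(triisopropylsilyloxy)phenyl]-2,3-dihydro-1-benzofuran-4-ol
Conditions: Pd(OAc)2 (5 mol %), P(o-tol)3 (10 mol %), Et3N, DMF, 90 °C
Reagents that add atoms: none
Why: Mizoroki–Heck coupling of the aryl iodide with the terminal styrene should give the (E)-stilbene arm by β-arylation, free phenols being tolerated under amine base.

Step 11
Reactants: 16 (2S,3S)-3-[3,5-bis(triisopropylsilyloxy)phenyl]-6-[(E)-2-(4-hydroxy-3-methoxyphenyl)ethenyl]-2-[3-methoxy-4-(triisopropylsilyloxy)phenyl]-2,3-dihydro-1-benzofuran-4-ol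
Product: 17 bisisorhapontigenin B, (2S,3S)-3-(3,5-dihydroxyphenyl)-2-(4-hydroxy-3-methoxyphenyl)-6-[(E)-2-(4-hydroxy-3-methoxyphenyl)ethenyl]-2,3-dihydro-1-benzofuran-4-ol
Conditions: Bu4NF / AcOH (1:1, 4 equiv), THF, 0 °C to rt, argon
Reagents that add atoms: none
Why: Fluoride cleaves the three aryl silyl ethers (desilylation), and the acetic acid buffer should keep the polyphenol from phenoxide autoxidation and from ring opening through the quinone methide, so the (2S,3S) centres persist.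

Compound list

1 | 5-bromobenzene-1,3-diol | Oc1cc(O)cc(Br)c1 | starting material
2 | 1-bromo-3,5-bis(triisopropylsilyloxy)benzene | Brc1cc(O[Si](C(C)C)(C(C)C)C(C)C)cc(O[Si](C(C)C)(C(C)C)C(C)C)c1 | intermediate
3 | 2-methoxy-4-vinylphenol | COc1cc(C=C)ccc1O | starting material
4 | (2-methoxy-4-vinylphenoxy)triisopropylsilane | COc1cc(C=C)ccc1O[Si](C(C)C)(C(C)C)C(C)C | intermediate
5 | (E)-1-[3,5-bis(triisopropylsilyloxy)phenyl]-2-[3-methoxy-4-(triisopropylsilyloxy)phenyl]ethene | COc1cc(/C=C/c2cc(O[Si](C(C)C)(C(C)C)C(C)C)cc(O[Si](C(C)C)(C(C)C)C(C)C)c2)ccc1O[Si](C(C)C)(C(C)C)C(C)C | intermediate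
6 | ethyl 3,5-dioxocyclohexane-1-carboxylate | CCOC(=O)C1CC(=O)CC(=O)C1 | starting material
7 | ethyl 4-diazo-3,5-dioxocyclohexane-1-carboxylate | CCOC(=O)C1CC(=O)C(=[N+]=[N-])C(=O)C1 | intermediate
8 | ring-open zwitterion (enolate and C2 benzylic cation, drawn rhodium-free; not isolated) | CCOC(=O)C1CC(=O)C(=C([O-])C1)[C@H](c1cc(O[Si](C(C)C)(C(C)C)C(C)C)cc(O[Si](C(C)C)(C(C)C)C(C)C)c1)[CH+]c1ccc(O[Si](C(C)C)(C(C)C)C(C)C)c(OC)c1 | intermediate
9 | ethyl (2S,3S)-3-[3,5-bis(triisopropylsilyloxy)phenyl]-2-[3-methoxy-4-(triisopropylsilyloxy)phenyl]-4-oxo-2,3,4,5,6,7-hexahydro-1-benzofuran-6-carboxylate (both C6 epimers) | CCOC(=O)C1CC(=O)C2=C(C1)O[C@H](c1ccc(O[Si](C(C)C)(C(C)C)C(C)C)c(OC)c1)[C@H]2c1cc(O[Si](C(C)C)(C(C)C)C(C)C)cc(O[Si](C(C)C)(C(C)C)C(C)C)c1 | intermediate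
10 | ethyl (2S,3S)-3-[3,5-bis(triisopropylsilyloxy)phenyl]-2-[3-methoxy-4-(triisopropylsilyloxy)phenyl]-4-oxo-2,3,4,7-tetrahydro-1-benzofuran-6-carboxylate (cross-conjugated dienone; not isolated) | CCOC(=O)C1=CC(=O)C2=C(C1)O[C@H](c1ccc(O[Si](C(C)C)(C(C)C)C(C)C)c(OC)c1)[C@H]2c1cc(O[Si](C(C)C)(C(C)C)C(C)C)cc(O[Si](C(C)C)(C(C)C)C(C)C)c1 | intermediate
11 | ethyl (2S,3S)-3-[3,5-bis(triisopropylsilyloxy)phenyl]-4-hydroxy-2-[3-methoxy-4-(triisopropylsilyloxy)phenyl]-2,3-dihydro-1-benzofuran-6-carboxylate | CCOC(=O)c1cc(O)c2c(c1)O[C@H](c1ccc(O[Si](C(C)C)(C(C)C)C(C)C)c(OC)c1)[C@H]2c1cc(O[Si](C(C)C)(C(C)C)C(C)C)cc(O[Si](C(C)C)(C(C)C)C(C)C)c1 | intermediate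
12 | (2S,3S)-3-[3,5-bis(triisopropylsilyloxy)phenyl]-6-(hydroxymethyl)-2-[3-methoxy-4-(triisopropylsilyloxy)phenyl]-2,3-dihydro-1-benzofuran-4-ol | OCc1cc(O)c2c(c1)O[C@H](c1ccc(O[Si](C(C)C)(C(C)C)C(C)C)c(OC)c1)[C@H]2c1cc(O[Si](C(C)C)(C(C)C)C(C)C)cc(O[Si](C(C)C)(C(C)C)C(C)C)c1 | intermediate
13 | (2S,3S)-3-[3,5-bis(triisopropylsilyloxy)phenyl]-4-hydroxy-2-[3-methoxy-4-(triisopropylsilyloxy)phenyl]-2,3-dihydro-1-benzofuran-6-carbaldehyde | O=Cc1cc(O)c2c(c1)O[C@H](c1ccc(O[Si](C(C)C)(C(C)C)C(C)C)c(OC)c1)[C@H]2c1cc(O[Si](C(C)C)(C(C)C)C(C)C)cc(O[Si](C(C)C)(C(C)C)C(C)C)c1 | intermediate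
14 | (2S,3S)-3-[3,5-bis(triisopropylsilyloxy)phenyl]-6-ethenyl-2-[3-methoxy-4-(triisopropylsilyloxy)phenyl]-2,3-dihydro-1-benzofuran-4-ol | C=Cc1cc(O)c2c(c1)O[C@H](c1ccc(O[Si](C(C)C)(C(C)C)C(C)C)c(OC)c1)[C@H]2c1cc(O[Si](C(C)C)(C(C)C)C(C)C)cc(O[Si](C(C)C)(C(C)C)C(C)C)c1 | intermediate
15 | 4-iodo-2-methoxyphenol | COc1cc(I)ccc1O | starting material
16 | (2S,3S)-3-[3,5-bis(triisopropylsilyloxy)phenyl]-6-[(E)-2-(4-hydroxy-3-methoxyphenyl)ethenyl]-2-[3-methoxy-4-(triisopropylsilyloxy)phenyl]-2,3-dihydro-1-benzofuran-4-ol | COc1cc(/C=C/c2cc(O)c3c(c2)O[C@H](c2ccc(O[Si](C(C)C)(C(C)C)C(C)C)c(OC)c2)[C@H]3c2cc(O[Si](C(C)C)(C(C)C)C(C)C)cc(O[Si](C(C)C)(C(C)C)C(C)C)c2)ccc1O | intermediate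
17 | bisisorhapontigenin B, (2S,3S)-3-(3,5-dihydroxyphenyl)-2-(4-hydroxy-3-methoxyphenyl)-6-[(E)-2-(4-hydroxy-3-methoxyphenyl)ethenyl]-2,3-dihydro-1-benzofuran-4-ol | COc1cc(/C=C/c2cc(O)c3c(c2)O[C@H](c2ccc(O)c(OC)c2)[C@H]3c2cc(O)cc(O)c2)ccc1O | target

Total step count: 11. Longest linear sequence: 9 steps (steps 1, 3, 5, 6, 7, 8, 9, 10, 11).

Steps most likely to fail

Step 5. The carbene transfer may show poor facial selectivity at C3, so the enantiomeric excess may be low. The hindered 1,2-disubstituted alkene may also attack too slowly, so that the carbenoid is diverted into functionalisation of the electron-rich arene rings. The fallback sets out from 5 and 6 and comes back at 12. Mn(OAc)3·2H2O (2.2 equiv) in AcOH at 70 °C effects the known oxidative radical [3+2] annulation of dione 6 with stilbene 5: the dione radical adds to the future C3, the benzylic radical is oxidised to the cation and the enol oxygen closes the ring. This gives the racemic trans keto ester F1. Dehydrogenation as in step 6 gives the racemic phenol F2. Acylation of the C4 hydroxyl with (1R)-(−)-menthyl chloroformate (pyridine, DMAP, CH2Cl2) gives two diastereomeric carbonates, from which the (2S,3S) menthyl carbonate F3 is separated by crystallisation or chromatography. (i-Bu)2AlH as in step 7 then reduces the ester and cleaves the carbonate, giving 12.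

Step 6. Proton transfer from the emerging phenol to unreacted enolate may stall the dehydrogenation, or the sulfur adduct may fail to eliminate cleanly in the presence of the ester. The fallback sets out from 9 and comes back at 11. LiN(SiMe3)2 and Me3SiCl (THF, −78 °C) give the trimethylsilyl dienol ether F4. Saegusa–Ito oxidation with Pd(OAc)2 (MeCN, rt) then installs the C5=C6 double bond, and tautomerisation delivers 11.

Step 10. The coupling may suffer from competing α-arylation of the styrene, from catalyst deactivation by the phenolate-rich partners, or from silyl loss in hot amine. The fallback sets out from 14 (together with 4) and comes back at 17. Cross metathesis of styrene 14 with an excess of silyl styrene 4 (second-generation Hoveyda–Grubbs catalyst, CH2Cl2, 40 °C) gives the (E)-stilbene with four silyl ethers F5. The conditions of step 11, with one more equivalent of fluoride, then give 17.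

Further compounds

F1 | step 5 | racemic trans keto ester, ethyl (2S,3S)- and (2R,3R)-3-[3,5-bis(triisopropylsilyloxy)phenyl]-2-[3-methoxy-4-(triisopropylsilyloxy)phenyl]-4-oxo-2,3,4,5,6,7-hexahydro-1-benzofuran-6-carboxylate | CCOC(=O)C1CC(=O)C2=C(C1)O[C@H](c1ccc(O[Si](C(C)C)(C(C)C)C(C)C)c(OC)c1)[C@H]2c1cc(O[Si](C(C)C)(C(C)C)C(C)C)cc(O[Si](C(C)C)(C(C)C)C(C)C)c1.CCOC(=O)C1CC(=O)C2=C(C1)O[C@@H](c1ccc(O[Si](C(C)C)(C(C)C)C(C)C)c(OC)c1)[C@@H]2c1cc(O[Si](C(C)C)(C(C)C)C(C)C)cc(O[Si](C(C)C)(C(C)C)C(C)C)c1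
F2 | step 5 | racemic phenol, ethyl (2S,3S)- and (2R,3R)-3-[3,5-bis(triisopropylsilyloxy)phenyl]-4-hydroxy-2-[3-methoxy-4-(triisopropylsilyloxy)phenyl]-2,3-dihydro-1-benzofuran-6-carboxylate | CCOC(=O)c1cc(O)c2c(c1)O[C@H](c1ccc(O[Si](C(C)C)(C(C)C)C(C)C)c(OC)c1)[C@H]2c1cc(O[Si](C(C)C)(C(C)C)C(C)C)cc(O[Si](C(C)C)(C(C)C)C(C)C)c1.CCOC(=O)c1cc(O)c2c(c1)O[C@@H](c1ccc(O[Si](C(C)C)(C(C)C)C(C)C)c(OC)c1)[C@@H]2c1cc(O[Si](C(C)C)(C(C)C)C(C)C)cc(O[Si](C(C)C)(C(C)C)C(C)C)c1
F3 | step 5 | (2S,3S) menthyl carbonate, ethyl (2S,3S)-3-[3,5-bis(triisopropylsilyloxy)phenyl]-4-{[(1R,2S,5R)-menthyloxy]carbonyloxy}-2-[3-methoxy-4-(triisopropylsilyloxy)phenyl]-2,3-dihydro-1-benzofuran-6-carboxylate | CCOC(=O)c1cc(OC(=O)O[C@@H]2C[C@H](C)CC[C@H]2C(C)C)c2c(c1)O[C@H](c1ccc(O[Si](C(C)C)(C(C)C)C(C)C)c(OC)c1)[C@H]2c1cc(O[Si](C(C)C)(C(C)C)C(C)C)cc(O[Si](C(C)C)(C(C)C)C(C)C)c1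
F4 | step 6 | trimethylsilyl dienol ether, ethyl (2S,3S)-3-[3,5-bis(triisopropylsilyloxy)phenyl]-2-[3-methoxy-4-(triisopropylsilyloxy)phenyl]-4-(trimethylsilyloxy)-2,3,6,7-tetrahydro-1-benzofuran-6-carboxylate | CCOC(=O)C1C=C(O[Si](C)(C)C)C2=C(C1)O[C@H](c1ccc(O[Si](C(C)C)(C(C)C)C(C)C)c(OC)c1)[C@H]2c1cc(O[Si](C(C)C)(C(C)C)C(C)C)cc(O[Si](C(C)C)(C(C)C)C(C)C)c1
F5 | step 10 | (E)-stilbene with four silyl ethers, (2S,3S)-3-[3,5-bis(triisopropylsilyloxy)phenyl]-2-[3-methoxy-4-(triisopropylsilyloxy)phenyl]-6-{(E)-2-[3-methoxy-4-(triisopropylsilyloxy)phenyl]ethenyl}-2,3-dihydro-1-benzofuran-4-ol | COc1cc(/C=C/c2cc(O)c3c(c2)O[C@H](c2ccc(O[Si](C(C)C)(C(C)C)C(C)C)c(OC)c2)[C@H]3c2cc(O[Si](C(C)C)(C(C)C)C(C)C)cc(O[Si](C(C)C)(C(C)C)C(C)C)c2)ccc1O[Si](C(C)C)(C(C)C)C(C)C
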